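## Retrosynthetic overview

1. The 2‑methoxy‑γ‑pyrone is the only ring and is formed last. It is cut at O1–C2 and C3–C4 into an α‑methyl acylketene (C4, C5‑Me, C6 and the side chain) and 1‑methoxyprop‑1‑yne (C2‑OMe, C3‑Me). This hetero‑[4+2] is the proposed new step.
2. The acylketene is released thermally (loss of t‑BuOH) from a tert‑butyl 2‑methyl‑3‑oxo ester.
3. The β‑keto ester comes from a crossed Claisen between 12‑acetoxydodecanoyl chloride and the lithium enolate of tert‑butyl propionate. The acid comes from 12‑hydroxydodecanoic acid and Ac2O, and the acetate is carried through unchanged.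
4. The ynol ether comes from chloroacetaldehyde dimethyl acetal (double elimination) and MeI.

Assumption: the target SMILES has no stereocentre and no stereogenic double bond, so it is achiral and "single enantiomer" is read as the constitution as drawn; 1‑methoxyprop‑1‑yne is treated as not purchasable and is made in step 3.

## Route

Step 1

Reactants: 1 12-hydroxydodecanoic acid; 2 acetic anhydride

Product: 3 12-acetoxydodecanoic acid

Conditions: Ac2O (2.5 equiv), pyridine (3 equiv), DMAP (5 mol%), CH2Cl2, 0 °C → rt, 3 h; then H2O, rt, 1 h; 1 M HCl wash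

Reagents that add atoms: acetic anhydride, CC(=O)OC(C)=O

Why: DMAP‑catalysed O‑acetylation of the primary alcohol (nucleophilic acyl substitution); the mixed anhydride formed at the carboxyl end is hydrolysed back to the acid in the aqueous stir.

Step 2

Reactants: 3 12-acetoxydodecanoic acid; 4 tert-butyl propionate

Product: 7 racemic tert-butyl 14-acetoxy-2-methyl-3-oxotetradecanoate, via 12-acetoxydodecanoyl chloride 5 (not isolated), via lithium enolate of tert-butyl propionate 6 (not isolated)

Conditions: (i) (COCl)2 (1.3 equiv), DMF (cat.), CH2Cl2, 0 °C → rt, concentrate; (ii) 4 (2.3 equiv), LDA (commercial, 2.2 equiv), THF, −78 °C, 45 min; (iii) 5 in THF added to 6, −78 °C, 30 min; sat. aq NH4Cl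

Reagents that add atoms: tert-butyl propionate, CCC(=O)OC(C)(C)C

Why: Crossed Claisen condensation in which the acid chloride is far more electrophilic than the acetate at −78 °C and the second equivalent of enolate deprotonates the β‑keto ester as it forms, which blocks double acylation; the C‑2 stereocentre forms racemic and becomes sp2 in step 4.

Step 3

Reactants: 8 chloroacetaldehyde dimethyl acetal; 9 iodomethane

Product: 11 1-methoxyprop-1-yne, via sodium methoxyacetylide 10 (not isolated)

Conditions: NaNH2 (commercial, 3.1 equiv), liq. NH3, −40 °C, 1 h; MeI (1.1 equiv), −60 → −33 °C, 1 h; NH3 off, cold brine, distil (bp ca. 65 °C), store over K2CO3 at −20 °C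

Reagents that add atoms: iodomethane, CI

Why: Amide‑induced loss of MeOH and then HCl from the chloroacetal gives methoxyacetylene, which is deprotonated in situ and C‑methylated by SN2 on MeI (acetylide alkylation in liquid ammonia).

Step 4

Reactants: 7 racemic tert-butyl 14-acetoxy-2-methyl-3-oxotetradecanoate; 11 1-methoxyprop-1-yne

Product: 13 11-(6-methoxy-3,5-dimethyl-4-oxo-4H-pyran-2-yl)undecyl acetate, via acylketene 12 (not isolated)

Conditions: 11 (4 equiv), PhCl (0.05 M), base‑washed sealed tube, 135 °C, 4 h

Reagents that add atoms: none

Why: Proposed new method: a thermal, catalyst‑free hetero‑[4+2] annulation of an α‑branched acylketene with an internal methyl ynol ether that gives a fully substituted α‑methoxy‑γ‑pyrone in one step — 7 loses t‑BuOH through the usual six‑membered retro‑ene transition state to give the s‑cis acylketene 12, the nucleophilic C‑2 of 11 (β to OMe) bonds to the electrophilic ketene carbon while the acyl oxygen closes on the oxocarbenium‑like C‑1 (asynchronous, pseudopericyclic), which fixes OMe at C‑2, Me at C‑3 and C‑5 and the chain at C‑6 and gives the aromatic pyranone directly with no elimination or oxidation step, and 11 has no β‑hydrogen on its O‑alkyl group so it cannot fragment by the retro‑ene path that destroys ethyl or tert‑butyl ynol ethers at this temperature; the closest known reaction type is the hetero‑Diels–Alder trapping of thermally generated acylketenes by enol ethers, ketene acetals and ynamines.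

## Compound list

1 | 12-hydroxydodecanoic acid | OCCCCCCCCCCCC(=O)O | starting material

2 | acetic anhydride | CC(=O)OC(C)=O | starting material

3 | 12-acetoxydodecanoic acid | CC(=O)OCCCCCCCCCCCC(=O)O | intermediate

4 | tert-butyl propionate | CCC(=O)OC(C)(C)C | starting material

5 | 12-acetoxydodecanoyl chloride (12-chloro-12-oxododecyl acetate) | CC(=O)OCCCCCCCCCCCC(=O)Cl | intermediate

6 | lithium enolate of tert-butyl propionate (lithium 1-tert-butoxyprop-1-en-1-olate, geometry of no consequence) | [Li+].[O-]C(=CC)OC(C)(C)C | intermediate

7 | racemic tert-butyl 14-acetoxy-2-methyl-3-oxotetradecanoate | CC(=O)OCCCCCCCCCCCC(=O)C(C)C(=O)OC(C)(C)C | intermediate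

8 | chloroacetaldehyde dimethyl acetal (2-chloro-1,1-dimethoxyethane) | COC(CCl)OC | starting material

9 | iodomethane | CI | starting material

10 | sodium methoxyacetylide | [Na+].[C-]#COC | intermediate

11 | 1-methoxyprop-1-yne | CC#COC | intermediate

12 | acylketene 13-methyl-12,14-dioxotetradec-13-en-1-yl acetate | CC(=O)OCCCCCCCCCCCC(=O)C(C)=C=O | intermediate

13 | 11-(6-methoxy-3,5-dimethyl-4-oxo-4H-pyran-2-yl)undecyl acetate | COc1oc(CCCCCCCCCCCOC(C)=O)c(C)c(=O)c1C | target

## Step count and risks

Total step count: 4. Longest linear sequence: 3 (steps 1, 2 and 4); step 3 is a one‑step side branch that joins at step 4.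

**Step 4 (the proposed new annulation).** Three things can go wrong. The ketene C=C may react by [2+2] and open and re‑close to the isomeric 4‑methoxy‑2‑pyranone. The ynol ether may be consumed by the enol of 7 or by t‑BuOH. The α‑branched tert‑butyl ester may release the ketene too slowly, so that isobutene loss and decarboxylation take over. The fallback is known chemistry, sets out from 3 and comes back at 13. Compound 3 is activated with CDI (THF, rt) to the imidazolide 12-(1H-imidazol-1-yl)-12-oxododecyl acetate F1. Commercial methyl 2‑methyl‑3‑oxopentanoate is doubly deprotonated with LDA (2.1 equiv, THF, −78 → 0 °C) to the dilithium dianion of methyl 2-methyl-3-oxopentanoate F2. F1 is added to F2 at −78 °C (γ‑acylation of a β‑keto ester dianion; the acetate is tolerated at this temperature) to give the triketide methyl 16-acetoxy-2,4-dimethyl-3,5-dioxohexadecanoate F3. DBU in toluene at 60 °C closes F3 to the α‑pyrone 11-(4-hydroxy-3,5-dimethyl-2-oxo-2H-pyran-6-yl)undecyl acetate F4. MeOTf (CH2Cl2, rt) then methylates the lactone carbonyl oxygen and gives the γ‑pyrone 13.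

**Step 3 (ynol ether).** The product is volatile, methoxyacetylene derivatives polymerise easily, and MeI can be lost to ammonia or amide. The fallback sets out from iodomethane 9, which stays the methyl source, and comes back at 11; the C2O unit now comes from commercial trichloroethylene and potassium methoxide. These two in THF (−40 °C → rt) give (E)-1,2-dichloro-1-methoxyethene F5 by addition of methoxide to dichloroacetylene formed in situ. n‑BuLi (2.2 equiv, Et2O, −78 → −40 °C) converts F5 by HCl elimination and Cl/Li exchange into lithium methoxyacetylide F6. Methylation with 9 (DMPU, −78 °C → rt) gives 11. The distillate cut is assayed by NMR and used as such, since hexane and 1‑chlorobutane are inert in step 4.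

**Step 2 (crossed Claisen).** The enolate may attack the acetate, and the product may be O‑ or C‑acylated a second time. The fallback sets out from 3 and comes back at 7. Compound 3 and Meldrum's acid (DCC, DMAP, CH2Cl2, 0 °C → rt) give the acyl Meldrum's acid 5-(12-acetoxy-1-hydroxydodecylidene)-2,2-dimethyl-1,3-dioxane-4,6-dione F7. Heating F7 with t‑BuOH in toluene (90 °C) gives tert-butyl 14-acetoxy-3-oxotetradecanoate F8 with loss of acetone and CO2. Mono‑C‑methylation with 9 (K2CO3, acetone, rt) gives 7.

## Further compounds

F1 | step 4 | 12-(1H-imidazol-1-yl)-12-oxododecyl acetate | CC(=O)OCCCCCCCCCCCC(=O)n1ccnc1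

F2 | step 4 | dilithium dianion of methyl 2-methyl-3-oxopentanoate (dilithium 1-methoxy-2-methylpenta-1,3-diene-1,3-diolate) | [Li+].[Li+].COC([O-])=C(C)C([O-])=CC

F3 | step 4 | methyl 16-acetoxy-2,4-dimethyl-3,5-dioxohexadecanoate | CC(=O)OCCCCCCCCCCCC(=O)C(C)C(=O)C(C)C(=O)OC

F4 | step 4 | 11-(4-hydroxy-3,5-dimethyl-2-oxo-2H-pyran-6-yl)undecyl acetate | CC(=O)OCCCCCCCCCCCc1oc(=O)c(C)c(O)c1C

F5 | step 3 | (E)-1,2-dichloro-1-methoxyethene | CO/C(Cl)=C\Cl

F6 | step 3 | lithium methoxyacetylide | [Li+].[C-]#COC

F7 | step 2 | 5-(12-acetoxy-1-hydroxydodecylidene)-2,2-dimethyl-1,3-dioxane-4,6-dione | CC(=O)OCCCCCCCCCCCC(O)=C1C(=O)OC(C)(C)OC1=O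

F8 | step 2 | tert-butyl 14-acetoxy-3-oxotetradecanoate | CC(=O)OCCCCCCCCCCCC(=O)CC(=O)OC(C)(C)C
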